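**Retrosynthetic overview**

- The ten-membered ring is closed last, at C3–C4, by a Ni/Cr-mediated (Nozaki–Hiyama–Kishi) addition of a (Z)-alkenyl iodide to an (E)-enal; this also creates the C3 carbinol.
- Key disconnection C6–C7: the enoate β-carbon C7 of a Morita–Baylis–Hillman-derived allylic bromide is made nucleophilic as a 2-(methoxycarbonyl)allylindium (an acrylate homoenolate equivalent) and joined to the aldehyde carbon of (Z)-3-iodobut-2-enal. The cis α-methylene-γ-lactone (first ring) closes in the same step, and C6 and C7 are set from C8.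
- The bromide comes from an α-silyloxy aldehyde; C8 is set by a D-proline aldol of acetone with dimethoxyacetaldehyde, C10 by chelation-controlled vinyl Grignard addition, and C1=C2–C3 by early cross-metathesis with crotonaldehyde.
- The angelate is put on the C8 hydroxyl just before ring closure. Ring order: lactone (step 9), then carbocycle (step 12).

Assumption: the SMILES is taken literally, i.e. the cis-fused lactone isomer (3S,6S,7R,8S,10S; 1E,4Z) in germacrane numbering, which is used for atom labels throughout (lactone O on C6; C7 bears C11(=C13H2)–C12(=O); angelate on C8; C10 carbinol with the C14 methyl; C4 bears the C15 methyl).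

**Step 1**
Reactants: 1 but-2-yn-1-ol
Product: 3 (2Z)-3-iodobut-2-en-1-ol, via cyclic alkenylaluminate 2 (not isolated)
Conditions: NaAlH2(OCH2CH2OCH3)2 (1.4 equiv), Et2O, 0 °C to rt; then I2 (1.5 equiv), THF, −78 to 0 °C
Reagents that add atoms: iodine (II)
Why: Hydroxyl-directed trans-hydroalumination of the propargylic alcohol puts aluminium on C3 inside the five-membered aluminate 2, and iodinolysis of the C–Al bond with retention gives only the (Z)-iodoalkene (Corey-type hydroalumination–iodination).

**Step 2**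
Reactants: 3 (2Z)-3-iodobut-2-en-1-ol
Product: 4 (2Z)-3-iodobut-2-enal
Conditions: MnO2 (15 equiv), CH2Cl2, rt, dark; used at once
Reagents that add atoms: none
Why: MnO2 oxidises the allylic alcohol selectively under neutral conditions, so the (Z)-β-iodoenal forms without alkene isomerisation (allylic oxidation).

**Step 3**
Reactants: 5 acetone; 6 2,2-dimethoxyacetaldehyde (60% aqueous solution)
Product: 7 (4S)-4-hydroxy-5,5-dimethoxypentan-2-one
Conditions: D-proline (30 mol%), acetone/DMSO (1:4), rt, 48 h
Reagents that add atoms: none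
Why: Proline-catalysed direct aldol reaction (List–Barbas type), in which the D-proline enamine of acetone adds to the si face of the aldehyde through the Houk–List hydrogen-bonded chair and so sets C8 as (S).

**Step 4**
Reactants: 7 (4S)-4-hydroxy-5,5-dimethoxypentan-2-one; 8 vinylmagnesium bromide
Product: 9 (3S,5S)-6,6-dimethoxy-3-methylhex-1-ene-3,5-diol
Conditions: 8 (3 equiv), THF/CH2Cl2, −78 °C; aq. NH4Cl work-up
Reagents that add atoms: none
Why: Chelation-controlled Grignard addition (1,3-induction), in which the magnesium alkoxide from the first equivalent ties C8–O and the ketone into a six-membered chelate and vinyl adds to the ketone face anti to the C8 substituent, setting C10 as (S) (1,3-anti diol), with the minor epimer removed by chromatography.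

**Step 5**
Reactants: 9 (3S,5S)-6,6-dimethoxy-3-methylhex-1-ene-3,5-diol; 10 (2E)-but-2-enal (crotonaldehyde)
Product: 11 (2E,4S,6S)-4,6-dihydroxy-7,7-dimethoxy-4-methylhept-2-enal
Conditions: second-generation Hoveyda–Grubbs catalyst RuCl2(H2IMes)(=CH-C6H4-2-O-i-Pr) (5 mol%), 10 (8 equiv), CH2Cl2, 40 °C
Reagents that add atoms: none
Why: Olefin cross-metathesis at the only alkene of 9, assisted by the free tertiary allylic hydroxyl, with the quaternary neighbour enforcing the (E)-enal.

**Step 6**
Reactants: 11 (2E,4S,6S)-4,6-dihydroxy-7,7-dimethoxy-4-methylhept-2-enal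
Product: 13 (2E,4S,6S)-4-methyl-4,6-bis(triethylsilyloxy)hept-2-enedial, via bis-silyl ether acetal 12 (not isolated)
Conditions: Et3SiOTf (4.5 equiv), 2,6-lutidine (6 equiv), CH2Cl2, −40 to 0 °C; then H2O, rt
Reagents that add atoms: triethylsilyl trifluoromethanesulfonate (CC[Si](CC)(CC)OS(=O)(=O)C(F)(F)F); water (O)
Why: Silyl triflate and 2,6-lutidine first silylate both hydroxyls and then turn the dimethyl acetal into a pyridinium-type adduct that water hydrolyses to the aldehyde (Fujioka acetal cleavage), so no aqueous acid touches the silyl ethers, the enal or the stereocentres.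

**Step 7**
Reactants: 13 dialdehyde; 14 methyl acrylate
Product: 15 methyl (4S,6S,7E)-3-hydroxy-6-methyl-2-methylidene-9-oxo-4,6-bis(triethylsilyloxy)non-7-enoate (both C3 epimers)
Conditions: 1,4-diazabicyclo[2.2.2]octane (DABCO, 1 equiv), 14 (6 equiv, neat), rt, 2–3 d
Reagents that add atoms: none
Why: Morita–Baylis–Hillman reaction, in which the DABCO–acrylate zwitterion adds to the strongly activated α-silyloxy aldehyde far faster than to the conjugated enal (whose β-carbon is shielded by the quaternary C10), the new carbinol centre being removed in step 8.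

**Step 8**
Reactants: 15 Morita–Baylis–Hillman adduct
Product: 16 methyl (2Z,4S,6S,7E)-2-(bromomethyl)-6-methyl-9-oxo-4,6-bis(triethylsilyloxy)nona-2,7-dienoate
Conditions: N-bromosuccinimide (1.3 equiv), Me2S (1.5 equiv), CH2Cl2, −20 to 0 °C
Reagents that add atoms: N-bromosuccinimide (O=C1CCC(=O)N1Br)
Why: Corey–Kim-type activation of the allylic alcohol as an alkoxysulfonium salt and SN2′ attack of bromide give the conjugated primary allylic bromide as the preferred (Z)-isomer (chain cis to CH2Br) under neutral conditions that spare silyl ethers and enal.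

**Step 9 (key step)**
Reactants: 16 allylic bromide; 4 (2Z)-3-iodobut-2-enal
Product: 18 (4S,5R)-5-[(1Z)-2-iodoprop-1-en-1-yl]-3-methylidene-4-[(1S,3S,4E)-3-methyl-6-oxo-1,3-bis(triethylsilyloxy)hex-4-en-1-yl]oxolan-2-one, via hydroxy ester 17 (not isolated)
Conditions: In (powder, 2 equiv), 4 (4 equiv), THF/sat. aq. NH4Cl (1:1), rt, 16 added over 2 h; then pyridinium p-toluenesulfonate (0.2 equiv), benzene, 60 °C
Reagents that add atoms: none
Why: Indium inserts into the C–Br bond to give a 2-(methoxycarbonyl)allylindium species in which C7, the normally electrophilic enoate β-carbon, is the nucleophile (acrylate homoenolate equivalent; Barbier-type Dreiding–Schmidt lactone annulation), and it bonds to the aldehyde carbon C6 of 4 through a Zimmerman–Traxler chair with the C8 branch axial (syn adduct, hence the cis lactone after acid-catalysed ring closure) and anti to the C8 silyloxy group in the A(1,3)-minimised rotamer, which sets C6 and C7 from C8, while the enal of 16 cannot be reached intramolecularly (a trans-cycloheptene would result) and is outcompeted by excess 4.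

**Step 10**
Reactants: 18 bis-silyl lactone
Product: 19 (4R,5R)-4-[(1S,3S,4E)-1,3-dihydroxy-3-methyl-6-oxohex-4-en-1-yl]-5-[(1Z)-2-iodoprop-1-en-1-yl]-3-methylideneoxolan-2-one
Conditions: HF·pyridine, pyridine/THF, 0 °C to rt
Reagents that add atoms: none
Why: Fluoride-driven desilylation (Si–F bond formation) removes both triethylsilyl groups under buffered conditions that neither open nor transpose the lactone.

**Step 11**
Reactants: 19 enal diol; 20 angelic acid, (2Z)-2-methylbut-2-enoic acid
Product: 22 (1S,3S,4E)-3-hydroxy-1-[(2R,3R)-2-[(1Z)-2-iodoprop-1-en-1-yl]-4-methylidene-5-oxooxolan-3-yl]-3-methyl-6-oxohex-4-en-1-yl (2Z)-2-methylbut-2-enoate, via mixed anhydride 21 (not isolated)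
Conditions: 20 (3 equiv), 2,4,6-trichlorobenzoyl chloride (3 equiv), Et3N (3 equiv), toluene, rt, 2 h; then 19, toluene, 75 °C
Reagents that add atoms: none
Why: Yamaguchi-type esterification through mixed anhydride 21, in which the secondary C8 hydroxyl attacks the unhindered angeloyl carbonyl, the tertiary C10 hydroxyl stays free, and the absence of DMAP avoids Z to E isomerisation of the angelate.

**Step 12**
Reactants: 22 iodo-enal angelate
Product: 23 (3aR,4S,6S,7E,9S,10Z,11aS)-6,9-dihydroxy-6,10-dimethyl-3-methylidene-2-oxo-2,3,3a,4,5,6,9,11a-octahydrocyclodeca[b]furan-4-yl (2Z)-2-methylbut-2-enoate (CNP0262559.5)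
Conditions: CrCl2 (10 equiv), NiCl2 (0.1 equiv), DMSO, rt, 0.002 M, slow addition of 22
Reagents that add atoms: none
Why: Nozaki–Hiyama–Kishi macrocyclisation, in which zerovalent nickel inserts into the C–I bond, transmetalation to trivalent chromium gives an alkenylchromium species with retained (Z)-geometry that adds only to the aldehyde, and C3 is set under macrocyclic control, attack on the outward face of the s-trans enal (C8 ester and C10 methyl pseudo-equatorial) being expected to give the (3S) alcohol.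

**Compound list**

1 | but-2-yn-1-ol | CC#CCO | starting material
2 | sodium 2,2-bis(2-methoxyethoxy)-3-methyl-2,5-dihydro-1,2-oxaaluminol-2-uide (cyclic alkenylaluminate) | CC1=CCO[Al-]1(OCCOC)OCCOC.[Na+] | intermediate (not isolated)
3 | (2Z)-3-iodobut-2-en-1-ol | C/C(I)=C/CO | intermediate
4 | (2Z)-3-iodobut-2-enal | C/C(I)=C/C=O | intermediate
5 | acetone | CC(C)=O | starting material
6 | 2,2-dimethoxyacetaldehyde | COC(OC)C=O | starting material
7 | (4S)-4-hydroxy-5,5-dimethoxypentan-2-one | CC(=O)C[C@H](O)C(OC)OC | intermediate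
8 | vinylmagnesium bromide | C=C[Mg]Br | starting material
9 | (3S,5S)-6,6-dimethoxy-3-methylhex-1-ene-3,5-diol | C=C[C@@](C)(O)C[C@H](O)C(OC)OC | intermediate
10 | (2E)-but-2-enal (crotonaldehyde) | C/C=C/C=O | starting material
11 | (2E,4S,6S)-4,6-dihydroxy-7,7-dimethoxy-4-methylhept-2-enal | O=C/C=C/[C@@](C)(O)C[C@H](O)C(OC)OC | intermediate
12 | (2E,4S,6S)-7,7-dimethoxy-4-methyl-4,6-bis(triethylsilyloxy)hept-2-enal | O=C/C=C/[C@@](C)(O[Si](CC)(CC)CC)C[C@H](O[Si](CC)(CC)CC)C(OC)OC | intermediate (not isolated)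
13 | (2E,4S,6S)-4-methyl-4,6-bis(triethylsilyloxy)hept-2-enedial | O=C/C=C/[C@@](C)(O[Si](CC)(CC)CC)C[C@H](O[Si](CC)(CC)CC)C=O | intermediate
14 | methyl acrylate | C=CC(=O)OC | starting material
15 | methyl (4S,6S,7E)-3-hydroxy-6-methyl-2-methylidene-9-oxo-4,6-bis(triethylsilyloxy)non-7-enoate (both C3 epimers) | O=C/C=C/[C@@](C)(O[Si](CC)(CC)CC)C[C@H](O[Si](CC)(CC)CC)C(O)C(=C)C(=O)OC | intermediate
16 | methyl (2Z,4S,6S,7E)-2-(bromomethyl)-6-methyl-9-oxo-4,6-bis(triethylsilyloxy)nona-2,7-dienoate | O=C/C=C/[C@@](C)(O[Si](CC)(CC)CC)C[C@H](O[Si](CC)(CC)CC)/C=C(\CBr)C(=O)OC | intermediate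
17 | methyl (3S,4S,6S,7E)-3-[(1R,2Z)-1-hydroxy-3-iodobut-2-en-1-yl]-6-methyl-2-methylidene-9-oxo-4,6-bis(triethylsilyloxy)non-7-enoate | C=C(C(=O)OC)[C@@H]([C@@H](O)/C=C(/C)I)[C@@H](O[Si](CC)(CC)CC)C[C@](C)(O[Si](CC)(CC)CC)/C=C/C=O | intermediate (not isolated)
18 | (4S,5R)-5-[(1Z)-2-iodoprop-1-en-1-yl]-3-methylidene-4-[(1S,3S,4E)-3-methyl-6-oxo-1,3-bis(triethylsilyloxy)hex-4-en-1-yl]oxolan-2-one | C=C1C(=O)O[C@@H](/C=C(/C)I)[C@H]1[C@@H](O[Si](CC)(CC)CC)C[C@](C)(O[Si](CC)(CC)CC)/C=C/C=O | intermediate
19 | (4R,5R)-4-[(1S,3S,4E)-1,3-dihydroxy-3-methyl-6-oxohex-4-en-1-yl]-5-[(1Z)-2-iodoprop-1-en-1-yl]-3-methylideneoxolan-2-one | C=C1C(=O)O[C@@H](/C=C(/C)I)[C@H]1[C@@H](O)C[C@](C)(O)/C=C/C=O | intermediate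
20 | angelic acid, (2Z)-2-methylbut-2-enoic acid | C/C=C(/C)C(=O)O | starting material
21 | (2Z)-2-methylbut-2-enoic 2,4,6-trichlorobenzoic anhydride | C/C=C(/C)C(=O)OC(=O)c1c(Cl)cc(Cl)cc1Cl | intermediate (not isolated)
22 | (1S,3S,4E)-3-hydroxy-1-[(2R,3R)-2-[(1Z)-2-iodoprop-1-en-1-yl]-4-methylidene-5-oxooxolan-3-yl]-3-methyl-6-oxohex-4-en-1-yl (2Z)-2-methylbut-2-enoate | C=C1C(=O)O[C@@H](/C=C(/C)I)[C@H]1[C@@H](OC(=O)/C(C)=C\C)C[C@](C)(O)/C=C/C=O | intermediate
23 | (3aR,4S,6S,7E,9S,10Z,11aS)-6,9-dihydroxy-6,10-dimethyl-3-methylidene-2-oxo-2,3,3a,4,5,6,9,11a-octahydrocyclodeca[b]furan-4-yl (2Z)-2-methylbut-2-enoate | C=C1C(=O)O[C@H]2/C=C(/C)[C@@H](O)/C=C/[C@@](C)(O)C[C@H](OC(=O)/C(C)=C\C)[C@@H]12 | target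

**Step count**

Total steps: 12. Longest linear sequence: 10 (steps 3 to 12, from acetone and 2,2-dimethoxyacetaldehyde); steps 1 and 2 make aldehyde 4 for the convergent step 9.

**Three steps most likely to fail**

Step 9 carries the most risk. After allylic transposition the allylindium species has a silyloxy group β to the metal and may eliminate it, the facial selectivity relative to C8 rests on a steric model, and the free enal of 16 and 18 can intercept the nucleophile. The fallback sets out from 16. Palladium-catalysed borylation (B2pin2, Pd2(dba)3, KOAc, toluene, 50 °C) gives the pinacol allylboronate F1, which does not β-eliminate. Sc(OTf)3-catalysed allylboration of excess 4 (toluene, 0 °C) then runs through a closed six-membered transition state organised by boron and gives hydroxy ester 17 after aqueous work-up. Lactonisation as in step 9 rejoins the route at 18.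

Step 11 is the second risk. The hindered C8 hydroxyl has to be acylated at 75 °C next to an enal to which it can add in a 5-exo oxa-Michael fashion, and angelates isomerise easily to tiglates. The fallback sets out from 19. The enal is masked with HC(OMe)3 and pyridinium p-toluenesulfonate in MeOH at 0 °C to give the diol dimethyl acetal F2. The same mixed-anhydride acylation, now with no enal present, gives the angelate dimethyl acetal F3. Mild hydrolysis (pyridinium p-toluenesulfonate, acetone/H2O, rt) rejoins the route at 22.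

Step 12 is the third risk. Ten-membered ring closure competes with protodeiodination and oligomerisation, and the C3 configuration is fixed only by ring conformation. The fallback sets out from 22. If the cyclisation gives mainly the C3-epimeric alcohol F4, MnO2 (CH2Cl2, rt) oxidises its doubly allylic hydroxyl to the cross-conjugated dienone F5. Reagent-controlled reduction with (R)-1-methyl-3,3-diphenyl-tetrahydro-1H,3H-pyrrolo[1,2-c][1,3,2]oxazaborole (the (R)-CBS catalyst) and catecholborane (toluene, −78 °C), the α-branched C4 alkenyl group acting as the large substituent, rejoins the route at 23.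

**Further compounds**

F1 | step 9 | methyl (2E,4S,6S,7E)-6-methyl-9-oxo-2-[(4,4,5,5-tetramethyl-1,3,2-dioxaborolan-2-yl)methyl]-4,6-bis(triethylsilyloxy)nona-2,7-dienoate | O=C/C=C/[C@@](C)(O[Si](CC)(CC)CC)C[C@H](O[Si](CC)(CC)CC)/C=C(\CB1OC(C)(C)C(C)(C)O1)C(=O)OC
F2 | step 11 | (4R,5R)-4-[(1S,3S,4E)-1,3-dihydroxy-6,6-dimethoxy-3-methylhex-4-en-1-yl]-5-[(1Z)-2-iodoprop-1-en-1-yl]-3-methylideneoxolan-2-one | C=C1C(=O)O[C@@H](/C=C(/C)I)[C@H]1[C@@H](O)C[C@](C)(O)/C=C/C(OC)OC
F3 | step 11 | (1S,3S,4E)-3-hydroxy-1-[(2R,3R)-2-[(1Z)-2-iodoprop-1-en-1-yl]-4-methylidene-5-oxooxolan-3-yl]-6,6-dimethoxy-3-methylhex-4-en-1-yl (2Z)-2-methylbut-2-enoate | C=C1C(=O)O[C@@H](/C=C(/C)I)[C@H]1[C@@H](OC(=O)/C(C)=C\C)C[C@](C)(O)/C=C/C(OC)OC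
F4 | step 12 | (3aR,4S,6S,7E,9R,10Z,11aS)-6,9-dihydroxy-6,10-dimethyl-3-methylidene-2-oxo-2,3,3a,4,5,6,9,11a-octahydrocyclodeca[b]furan-4-yl (2Z)-2-methylbut-2-enoate | C=C1C(=O)O[C@H]2/C=C(/C)[C@H](O)/C=C/[C@@](C)(O)C[C@H](OC(=O)/C(C)=C\C)[C@@H]12
F5 | step 12 | (3aR,4S,6S,7E,10Z,11aS)-6-hydroxy-6,10-dimethyl-3-methylidene-2,9-dioxo-2,3,3a,4,5,6,9,11a-octahydrocyclodeca[b]furan-4-yl (2Z)-2-methylbut-2-enoate | C=C1C(=O)O[C@H]2/C=C(/C)C(=O)/C=C/[C@@](C)(O)C[C@H](OC(=O)/C(C)=C\C)[C@@H]12
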